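The plan grows ring A onto a preformed five-membered oxygen ring instead of starting from an arene. The feature exploited is C7a: bonded to O1, C3a and C7, it has the bonding pattern of an ester carbon and is traced back to the carbonyl of a trans-4-methyl-5-aryl-γ-butyrolactone, whose stereocentres (future C3 and C2) stem from one anti-crotylboration. The precursor is that lactone with a 3-oxobutyl chain on its α-carbon (future C3a). In a single operation base forges C7–C7a by Claisen closure, freeing the C2 hydroxyl, and mild acid re-attaches O1 to C7a, delivering the bicyclic vinylogous ester with its ketone at C6. The saturated C4–C5 edge then permits regiospecific C5 formylation before a mild aromatisation.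

Key step: step 7

Assumption: the (R)-enantiomer of the phosphoric acid catalyst is taken to direct the crotyl group to the Re face of 1, as it does for simple aryl aldehydes, which gives the (1R,2R) alcohol.

Step 1
Reactants: 1 3,4,5-trimethoxybenzaldehyde; 2 (E)-crotylboronic acid pinacol ester
Product: 4 (1R,2R)-2-methyl-1-(3,4,5-trimethoxyphenyl)but-3-en-1-ol, via pinacol borate ester 3 (not isolated)
Conditions: (R)-3,3'-bis(2,4,6-triisopropylphenyl)-1,1'-binaphthyl-2,2'-diyl hydrogen phosphate [(R)-TRIP] (5 mol%), toluene, −30 °C; aq. NaHCO3 work-up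
Reagents that add atoms: none
Why: In this chiral Brønsted-acid-catalysed crotylboration, a closed chair (Zimmerman–Traxler) transition state turns the E geometry of 2 into the anti relationship, while the catalyst, hydrogen-bonded to a boronate oxygen and the formyl hydrogen, selects the Re face, so both centres should be set as R.

Step 2
Reactants: 4 (1R,2R)-2-methyl-1-(3,4,5-trimethoxyphenyl)but-3-en-1-ol
Product: 6 (1R,2R)-2-methyl-1-(3,4,5-trimethoxyphenyl)butane-1,4-diol, via O,C-bis(9-BBN) adduct 5 (not isolated)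
Conditions: 9-borabicyclo[3.3.1]nonane (9-BBN, 2.3 equiv), THF, 0 °C to rt; then aq. NaOH, 30% H2O2, 0 °C to rt
Reagents that add atoms: hydrogen peroxide, OO
Why: In this anti-Markovnikov hydroboration–oxidation the bulky borane places boron on the terminal carbon (one further equivalent is consumed by the hydroxyl), and neither stereocentre is touched.

Step 3
Reactants: 6 (1R,2R)-2-methyl-1-(3,4,5-trimethoxyphenyl)butane-1,4-diol
Product: 8 (4R,5R)-4-methyl-5-(3,4,5-trimethoxyphenyl)oxolan-2-one, via lactol 7 (not isolated)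
Conditions: 2,2,6,6-tetramethylpiperidin-1-oxyl (TEMPO, 10 mol%), PhI(OAc)2 (2.5 equiv), CH2Cl2, rt
Reagents that add atoms: none
Why: In this oxoammonium-mediated oxidative lactonisation of a 1,4-diol the unhindered primary alcohol is oxidised first, the hydroxy aldehyde closes to the lactol, and a second oxidation gives the trans lactone with both centres intact.

Step 4
Reactants: 9 2-(2-bromoethyl)-2-methyl-1,3-dioxolane
Product: 10 2-(2-iodoethyl)-2-methyl-1,3-dioxolane
Conditions: NaI (3 equiv), NaHCO3 (0.1 equiv), acetone, reflux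
Reagents that add atoms: sodium iodide, [Na+].[I-]
Why: This Finkelstein halide exchange is driven by precipitation of the bromide salt and supplies the more reactive electrophile, so that substitution can outrun elimination in step 5.

Step 5
Reactants: 8 (4R,5R)-4-methyl-5-(3,4,5-trimethoxyphenyl)oxolan-2-one; 10 2-(2-iodoethyl)-2-methyl-1,3-dioxolane
Product: 12 (3R,4R,5R)-4-methyl-3-[2-(2-methyl-1,3-dioxolan-2-yl)ethyl]-5-(3,4,5-trimethoxyphenyl)oxolan-2-one, via lithium enolate 11 (not isolated)
Conditions: LiN(iPr)2 (1.05 equiv), THF, −78 °C; N,N'-dimethylpropyleneurea (DMPU, 3 equiv), 10 (1.5 equiv), −78 to −20 °C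
Reagents that add atoms: none
Why: In this SN2 alkylation of a lactone enolate the iodide should approach the face opposite the adjacent C4 methyl and set C3 trans to it (R), a centre that is erased on aromatisation, so its purity is not critical.

Step 6
Reactants: 12 (3R,4R,5R)-4-methyl-3-[2-(2-methyl-1,3-dioxolan-2-yl)ethyl]-5-(3,4,5-trimethoxyphenyl)oxolan-2-one
Product: 13 (3R,4R,5R)-4-methyl-3-(3-oxobutyl)-5-(3,4,5-trimethoxyphenyl)oxolan-2-one
Conditions: 1 M HCl, THF, rt
Reagents that add atoms: water, O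
Why: Acid-catalysed acetal hydrolysis cleaves the dioxolane of a methyl ketone under conditions too mild to open the lactone or ionise its benzylic C–O bond.

Step 7
Reactants: 13 (3R,4R,5R)-4-methyl-3-(3-oxobutyl)-5-(3,4,5-trimethoxyphenyl)oxolan-2-one
Product: 16 (2R,3R,3aR)-3-methyl-2-(3,4,5-trimethoxyphenyl)-3,3a,4,5-tetrahydro-1-benzofuran-6(2H)-one (C3a–C4 bond trans to the 3-methyl so that 3a-H is cis to it), via potassium dionate 14 (not isolated), via hydroxy dione 15 (not isolated)
Conditions: KOtBu (2.2 equiv), THF, 0 °C to rt; AcOH (2.5 equiv); crude, pyridinium p-toluenesulfonate (10 mol%), toluene, 4 Å molecular sieves, 50 °C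
Reagents that add atoms: none
Why: Under reversible deprotonation by KOtBu only the methyl-side enolate (C7) has an electrophile within reach; it adds to the lactone carbonyl C7a, the tetrahedral adduct ejects the C2 alkoxide, and proton transfer stores the product as the stabilised dionate 14, which pulls all equilibria forward. The closest known reaction type is the intramolecular Claisen (Dieckmann-type) cyclisation of δ-keto esters to cyclohexane-1,3-diones, followed by acid-catalysed enol etherification of a 1,3-dione by an alcohol. The carbocycle closes 6-(enolendo)-exo-trig, and after acidification the C2 hydroxyl of 15 adds 5-exo-trig to C7a, with water lost towards C7 to give the conjugated C7=C7a enol ether. No stereocentre is created: C2 and C3 lie γ and β to the nearest carbonyl and none of their bonds is broken, while the only labile centre, C3a, should keep its C4 branch trans to the methyl and disappears on aromatisation anyway. Two regiochemical choices are needed and ring size settles both, since the methylene enolate could only make a four-membered ring and closure of the hydroxyl on C6 would need a bridged seven-membered ring. The buffered acid is chosen so that oxygen acts as the nucleophile and the electron-rich benzylic C2–O bond does not ionise, which keeps C2 as R.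

Step 8
Reactants: 16 (2R,3R,3aR)-3-methyl-2-(3,4,5-trimethoxyphenyl)-3,3a,4,5-tetrahydro-1-benzofuran-6(2H)-one
Product: 18 (2R,3R,3aR,5Z)-5-(hydroxymethylidene)-3-methyl-2-(3,4,5-trimethoxyphenyl)-3,3a,4,5-tetrahydro-1-benzofuran-6(2H)-one, via lithium dienolate 17 (not isolated)
Conditions: LiN(iPr)2 (1.1 equiv), THF, −78 °C; HCO2Et (3 equiv), −78 to 0 °C; cold 0.5 M HCl to pH 4
Reagents that add atoms: ethyl formate, CCOC=O
Why: Kinetic deprotonation of a vinylogous ester occurs at the α' carbon (Stork–Danheiser regiochemistry, here C5), and crossed Claisen formylation there gives the chelated, fully enolised β-keto aldehyde, which fixes the future side-chain position without relying on arene directing effects.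

Step 9
Reactants: 18 (2R,3R,3aR,5Z)-5-(hydroxymethylidene)-3-methyl-2-(3,4,5-trimethoxyphenyl)-3,3a,4,5-tetrahydro-1-benzofuran-6(2H)-one
Product: 20 (2R,3R)-6-hydroxy-3-methyl-2-(3,4,5-trimethoxyphenyl)-2,3-dihydro-1-benzofuran-5-carbaldehyde, via formyl dienone 19 (not isolated)
Conditions: 2,3-dichloro-5,6-dicyano-1,4-benzoquinone (DDQ, 1.05 equiv), 1,4-dioxane, rt
Reagents that add atoms: none
Why: In this quinone dehydrogenation of a 2-hydroxymethylene ketone the enolised β-keto aldehyde should give up the C4 hydride already at room temperature, the C4=C5 dienone 19 tautomerises at once to the phenol by loss of 3a-H, and the formyl group para to O1 makes the product electron-poorer, so further hydride loss from C2 or C3 is disfavoured.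

Step 10
Reactants: 20 (2R,3R)-6-hydroxy-3-methyl-2-(3,4,5-trimethoxyphenyl)-2,3-dihydro-1-benzofuran-5-carbaldehyde
Product: 21 (2R,3R)-6-methoxy-3-methyl-2-(3,4,5-trimethoxyphenyl)-2,3-dihydro-1-benzofuran-5-carbaldehyde
Conditions: MeI (2 equiv), K2CO3 (2 equiv), DMF, rt
Reagents that add atoms: iodomethane, CI
Why: This is a Williamson O-methylation of the only acidic site, a salicylaldehyde-type phenol, under conditions that affect neither the aldehyde nor C2 and C3.

Step 11
Reactants: 21 (2R,3R)-6-methoxy-3-methyl-2-(3,4,5-trimethoxyphenyl)-2,3-dihydro-1-benzofuran-5-carbaldehyde; 22 5-(ethylsulfonyl)-1-phenyl-1H-tetrazole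
Product: 25 (2R,3R)-6-methoxy-3-methyl-5-[(1E)-prop-1-en-1-yl]-2-(3,4,5-trimethoxyphenyl)-2,3-dihydro-1-benzofuran, via potassiated sulfone 23 (not isolated), via alkoxide adduct 24 (not isolated)
Conditions: 22 (1.3 equiv), KN(SiMe3)2 (1.25 equiv), DME, −60 °C; then 21, −60 °C to rt; aq. NH4Cl
Reagents that add atoms: none
Why: In this Julia–Kocienski olefination the metallated sulfone adds to the aldehyde, Smiles transfer of the tetrazole to oxygen and loss of SO2 and the tetrazolone release the alkene, the (E)-isomer should dominate strongly for an electron-rich aryl aldehyde with a potassium counter-ion in DME, and no acid meets the sensitive styrene or the C2–O1 bond.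

Compound list
1 | 3,4,5-trimethoxybenzaldehyde | COc1cc(C=O)cc(OC)c1OC | starting material
2 | (E)-crotylboronic acid pinacol ester | C/C=C/CB1OC(C)(C)C(C)(C)O1 | starting material
3 | pinacol borate ester of 4 | CC1(C)OB(O[C@@H](c2cc(OC)c(OC)c(OC)c2)[C@H](C)C=C)OC1(C)C | intermediate
4 | (1R,2R)-2-methyl-1-(3,4,5-trimethoxyphenyl)but-3-en-1-ol | O[C@@H](c1cc(OC)c(OC)c(OC)c1)[C@H](C)C=C | intermediate
5 | O,C-bis(9-BBN) adduct of 4 (borinate on the C1 oxygen, B-alkyl at C4) | O(B1C2CCCC1CCC2)[C@@H](c1cc(OC)c(OC)c(OC)c1)[C@H](C)CCB1C2CCCC1CCC2 | intermediate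
6 | (1R,2R)-2-methyl-1-(3,4,5-trimethoxyphenyl)butane-1,4-diol | O[C@@H](c1cc(OC)c(OC)c(OC)c1)[C@H](C)CCO | intermediate
7 | (4R,5R)-4-methyl-5-(3,4,5-trimethoxyphenyl)oxolan-2-ol (anomer mixture) | OC1O[C@@H](c2cc(OC)c(OC)c(OC)c2)[C@H](C)C1 | intermediate
8 | (4R,5R)-4-methyl-5-(3,4,5-trimethoxyphenyl)oxolan-2-one | O=C1O[C@@H](c2cc(OC)c(OC)c(OC)c2)[C@H](C)C1 | intermediate
9 | 2-(2-bromoethyl)-2-methyl-1,3-dioxolane | CC1(CCBr)OCCO1 | starting material
10 | 2-(2-iodoethyl)-2-methyl-1,3-dioxolane | CC1(CCI)OCCO1 | intermediate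
11 | lithium enolate of 8 | [Li]OC1=C[C@@H](C)[C@H](c2cc(OC)c(OC)c(OC)c2)O1 | intermediate
12 | (3R,4R,5R)-4-methyl-3-[2-(2-methyl-1,3-dioxolan-2-yl)ethyl]-5-(3,4,5-trimethoxyphenyl)oxolan-2-one | O=C1O[C@@H](c2cc(OC)c(OC)c(OC)c2)[C@H](C)[C@H]1CCC3(C)OCCO3 | intermediate
13 | (3R,4R,5R)-4-methyl-3-(3-oxobutyl)-5-(3,4,5-trimethoxyphenyl)oxolan-2-one | O=C1O[C@@H](c2cc(OC)c(OC)c(OC)c2)[C@H](C)[C@H]1CCC(C)=O | intermediate
14 | potassium enolate of 15 | [K+].[O-]C1=CC(=O)CC[C@@H]1[C@@H](C)[C@@H](O)c1cc(OC)c(OC)c(OC)c1 | intermediate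
15 | (4R)-4-[(1R,2R)-1-hydroxy-1-(3,4,5-trimethoxyphenyl)propan-2-yl]cyclohexane-1,3-dione | O=C1CC(=O)CC[C@@H]1[C@@H](C)[C@@H](O)c1cc(OC)c(OC)c(OC)c1 | intermediate
16 | (2R,3R,3aR)-3-methyl-2-(3,4,5-trimethoxyphenyl)-3,3a,4,5-tetrahydro-1-benzofuran-6(2H)-one (3a-H cis to the 3-methyl) | O=C1C=C2O[C@@H](c3cc(OC)c(OC)c(OC)c3)[C@H](C)[C@H]2CC1 | intermediate
17 | lithium C5=C6 dienolate of 16 | [Li]OC1=CC[C@@H]2[C@@H](C)[C@H](c3cc(OC)c(OC)c(OC)c3)OC2=C1 | intermediate
18 | (2R,3R,3aR,5Z)-5-(hydroxymethylidene)-3-methyl-2-(3,4,5-trimethoxyphenyl)-3,3a,4,5-tetrahydro-1-benzofuran-6(2H)-one | O/C=C1\C(=O)C=C2O[C@@H](c3cc(OC)c(OC)c(OC)c3)[C@H](C)[C@H]2C1 | intermediate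
19 | (2R,3R)-3-methyl-6-oxo-2-(3,4,5-trimethoxyphenyl)-2,3,3a,6-tetrahydro-1-benzofuran-5-carbaldehyde (keto tautomer of 20, 3a-H cis to the methyl) | O=CC1=C[C@@H]2[C@@H](C)[C@H](c3cc(OC)c(OC)c(OC)c3)OC2=CC1=O | intermediate
20 | (2R,3R)-6-hydroxy-3-methyl-2-(3,4,5-trimethoxyphenyl)-2,3-dihydro-1-benzofuran-5-carbaldehyde | O=Cc1cc2c(cc1O)O[C@@H](c1cc(OC)c(OC)c(OC)c1)[C@@H]2C | intermediate
21 | (2R,3R)-6-methoxy-3-methyl-2-(3,4,5-trimethoxyphenyl)-2,3-dihydro-1-benzofuran-5-carbaldehyde | O=Cc1cc2c(cc1OC)O[C@@H](c1cc(OC)c(OC)c(OC)c1)[C@@H]2C | intermediate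
22 | 5-(ethylsulfonyl)-1-phenyl-1H-tetrazole | CCS(=O)(=O)c1nnnn1-c1ccccc1 | starting material
23 | potassium α-sulfonyl carbanion of 22 | [K+].C[CH-]S(=O)(=O)c1nnnn1-c1ccccc1 | intermediate
24 | potassium β-alkoxy sulfone from 23 and 21 (two new centres, mixture) | [K+].[O-]C(C(C)S(=O)(=O)c1nnnn1-c1ccccc1)c1cc2c(cc1OC)O[C@@H](c1cc(OC)c(OC)c(OC)c1)[C@@H]2C | intermediate
25 | (2R,3R)-6-methoxy-3-methyl-5-[(1E)-prop-1-en-1-yl]-2-(3,4,5-trimethoxyphenyl)-2,3-dihydro-1-benzofuran | C/C=C/c1cc2c(cc1OC)O[C@@H](c1cc(OC)c(OC)c(OC)c1)[C@@H]2C | target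

Total step count: 11. Longest linear sequence: 10 steps (1, 2, 3, 5, 6, 7, 8, 9, 10, 11).

Steps most likely to fail

**Step 7.**
- Risk: Until the dionate has formed, opening of the lactone is reversible. Intermolecular aldol condensation of the methyl ketone, or retro-Michael loss of the oxobutyl chain, may therefore outrun ring closure. In the acid stage, ionisation at C2 may erode the trans relationship.
- Fallback: Lactone opening is separated from C–C bond formation. The fallback sets out from 12.
  - ClMgN(OMe)Me (from MeNH(OMe)·HCl and iPrMgCl, THF, −20 °C) opens the lactone to the γ-hydroxy Weinreb amide F1.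
  - TBSOTf and 2,6-lutidine cap the benzylic hydroxyl to give the silyl ether F2.
  - Pyridinium p-toluenesulfonate in wet acetone frees the methyl ketone F3.
  - KN(SiMe3)2 (2.2 equiv, THF, −78 to 0 °C) closes the kinetic methyl enolate onto the Weinreb amide, whose chelated adduct cannot revert, to give the silyloxy dione F4.
  - Aqueous HF in MeCN removes the silyl group, and the freed hydroxyl closes onto C7a. The route is rejoined at 16.

**Step 5.**
- Risk: The basic enolate may take HI out of the iodide by E2 elimination. Proton exchange between product and enolate may also cause double alkylation and stalled conversion.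
- Fallback: Substitution is replaced by conjugate addition. The fallback sets out from 8.
  - LiN(iPr)2, TBSCl and DMPU (THF, −78 °C) give the silyl ketene acetal F5.
  - Sc(OTf)3-catalysed Mukaiyama–Michael addition to but-3-en-2-one (CH2Cl2, −78 °C) gives the silyl enol ether F6, again with attack anti to the methyl.
  - 1 M HCl in THF cleaves the silyl enol ether. The route is rejoined at 13, so that 10 and 12 are not needed.

**Step 9.**
- Risk: The quinone may go on to abstract hydride from C2 or C3, which would flatten the heterocycle to a benzofuran and destroy both stereocentres. It may also add to the enol instead of oxidising it.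
- Fallback: Hydride abstraction is replaced by a selenoxide syn elimination. The fallback sets out from 18.
  - PhSeCl and pyridine (CH2Cl2, 0 °C) selenenylate the β-keto aldehyde at C5 to give the α-phenylselanyl keto aldehyde F7.
  - One equivalent of mCPBA at −78 °C gives the selenoxide F8. This oxidant is chosen over H2O2 so that the electron-rich aldehyde is not oxidised further.
  - On warming, F8 eliminates towards C4–H to give 19, which tautomerises. The route is rejoined at 20.

Further compounds
F1 | step 7 | (2R,3R,4R)-4-hydroxy-N-methoxy-N,3-dimethyl-2-[2-(2-methyl-1,3-dioxolan-2-yl)ethyl]-4-(3,4,5-trimethoxyphenyl)butanamide | CON(C)C(=O)[C@H](CCC1(C)OCCO1)[C@@H](C)[C@@H](O)c1cc(OC)c(OC)c(OC)c1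
F2 | step 7 | tert-butyldimethylsilyl ether of F1 | CON(C)C(=O)[C@H](CCC1(C)OCCO1)[C@@H](C)[C@@H](O[Si](C)(C)C(C)(C)C)c1cc(OC)c(OC)c(OC)c1
F3 | step 7 | (2R,3R,4R)-4-[tert-butyl(dimethyl)silyl]oxy-N-methoxy-N,3-dimethyl-2-(3-oxobutyl)-4-(3,4,5-trimethoxyphenyl)butanamide | CON(C)C(=O)[C@H](CCC(C)=O)[C@@H](C)[C@@H](O[Si](C)(C)C(C)(C)C)c1cc(OC)c(OC)c(OC)c1
F4 | step 7 | tert-butyldimethylsilyl ether of 15 | O=C1CC(=O)CC[C@@H]1[C@@H](C)[C@@H](O[Si](C)(C)C(C)(C)C)c1cc(OC)c(OC)c(OC)c1
F5 | step 5 | tert-butyl(dimethyl){[(2R,3R)-3-methyl-2-(3,4,5-trimethoxyphenyl)-2,3-dihydrofuran-5-yl]oxy}silane | CC(C)(C)[Si](C)(C)OC1=C[C@@H](C)[C@H](c2cc(OC)c(OC)c(OC)c2)O1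
F6 | step 5 | tert-butyldimethylsilyl enol ether of 13 (C=C towards the chain, geometry undefined) | O=C1O[C@@H](c2cc(OC)c(OC)c(OC)c2)[C@H](C)[C@H]1CC=C(C)O[Si](C)(C)C(C)(C)C
F7 | step 9 | (2R,3R,3aR)-3-methyl-6-oxo-5-(phenylselanyl)-2-(3,4,5-trimethoxyphenyl)-2,3,3a,4,5,6-hexahydro-1-benzofuran-5-carbaldehyde (C5 undefined) | O=CC1(C[C@@H]2[C@@H](C)[C@H](c3cc(OC)c(OC)c(OC)c3)OC2=CC1=O)[Se]c1ccccc1
F8 | step 9 | selenoxide of F7 | O=CC1(C[C@@H]2[C@@H](C)[C@H](c3cc(OC)c(OC)c(OC)c3)OC2=CC1=O)[Se](=O)c1ccccc1
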